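## Analysis of the target

Compound 22 is a biflavonoid. It joins a 5-hydroxy-7-methoxyflavone to a 5,7-dihydroxy-2-(4-hydroxyphenyl)chroman-4-one (a flavanone). The bond runs from C3' of the flavone ring B to C3 of the flavanone. The only stereocentres are the adjacent flavanone carbons C2 (S) and C3 (R). Their hydrogens are anti, so both aryl groups are equatorial (2,3-trans). C3 is benzylic and alpha to the ketone, so it epimerises readily and settles in the trans arrangement. C2 can only be lost by retro-oxa-Michael ring opening under base. The sensitive features are five free phenols next to one methyl ether that must be kept, the base-labile flavanone, and two pyranones that are electrophilic at C2. The difficulty lies in the hindered bond between a stereogenic sp3 carbon and an ortho-oxygenated arene, in the absolute configuration at C2, and in telling the 7-methoxy group apart from the other oxygens. The strategy rests on the linking ring itself. It carries flavanone C3 at C3', oxygen at C4' and flavone C2 at C1', so the oxygen is ortho to one heterocycle and para to the other. This is the pattern that a 1-substituted 2-oxybutadiene and an acceptor-substituted terminal alkyne give after cycloaddition and dehydrogenation, so the ring can be built with both halves already attached.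

## Retrosynthetic reasoning

22 from 21. The five phenols are unmasked last from benzyl ethers. One neutral hydrogenolysis then removes all of them, and the methyl ether is left alone. Nothing basic touches the finished flavanone.

21 from 18 and 19. The C2–aryl bond of the flavanone is cut. This places both stereocentres at the end of the route, after all hot or basic C–C bond formations. The forward step is an enantioselective conjugate arylation of the isoflavone half of 18 with boronic acid 19. Only C2 needs catalyst control, because C3 relaxes from the cis epimer 20 to trans 21.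

18 from 8 and 16. The linking ring is opened at C2'–C3' and C1'–C6'. This is preferred to a cut at the biaryl-type C3–C3' bond, because a cross-coupling there would join two hindered, ortho-substituted partners. The forward step is a [4+2] cycloaddition of diene 8 with alkyne 16 to give cycloadduct 17, which is dehydrogenated in the same flask. It must deliver one regioisomer.

8 from 3 and 5. The enol ether double bond is made by olefination of aldehyde 3 with the benzyloxy ketophosphonate 5, giving enone 6. The acetyl group of 6 becomes the vinyl group through enol triflate 7 and reductive removal of the triflate. This avoids hydride reagents and unstabilised ylides, which could attack the chromone.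

3 from 1, and 5 from 4. Aldehyde 3 comes from acetophenone 2 by formylative chromone closure. Compound 2 is the dibenzyl ether of 1. Phosphonate 5 comes from diazo compound 4 by carbenoid O–H insertion.

16 from 10 and 11. The alkyne carbon is added to aldehyde 15 by one-carbon homologation, again with 4. Aldehyde 15 comes from ester 13 through alcohol 14. Ester 13 comes from condensation of acetophenone 10 with oxalate 11 through diketo ester 12. Compound 10 is the monobenzyl ether of 9, which already holds the methyl ether in the right place.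

## Alternatives that were turned down

Alternative 1: The flavone pyranone is cut at C4a–C4, C4–C3 and O1–C2. This leads to 2-iodo-5-methoxybenzene-1,3-diol A2, carbon monoxide A4 and aryl alkyne A3, which already contains the complete enantiopure flavanone. The forward step is a palladium-catalysed carbonylative alkyne coupling in a secondary amine, followed by 6-endo closure of the ynone by an ortho hydroxyl, giving A1.
- For: three bonds and a ring form in one precedented operation. The symmetry of A2 makes either hydroxyl suitable, and the 5-hydroxyl comes out unprotected.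
- Against: it solves only the easy half. A3 presupposes the hindered C3–C3' bond and both stereocentres. The flavanone, with its acidic C3–H and openable C2–O bond, would be heated in a nucleophilic amine, so C2 could be lost by ring opening. A 5-exo closure could also compete.
- Comparison: it is stronger on convergence and on protecting-group economy at the flavone 5-oxygen. The chosen route instead makes the hindered junction by building ring B around it, and sets the stereocentres after all such conditions.

Alternative 2: Ring C of the flavanone is cut at O1–C2 and C3–C4. This leads to 3,5-bis(benzyloxy)-2-(dimethoxymethyl)phenol A6 and E-stilbene A7. A chiral phosphoric acid would ionise A6 to an ortho-quinone methide cation. Its methide carbon bonds to the alkene carbon bearing ring B, and the phenol oxygen captures the cation at the carbon bearing the 4-benzyloxyphenyl group. The product is the 4-methoxyflavan A5.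
- For: both stereocentres and the ring form together. The trans relationship follows from the alkene geometry and the absolute sense from the catalyst.
- Against: A5 is at the wrong oxidation level at C4. The methyl ether must be hydrolysed and the alcohol oxidised on an acid-sensitive, electron-rich benzylic ether, which can ionise and scramble C2. A 1,2-diaryl ethene with an ortho-substituted, carbonate-bearing aryl group is a much poorer 2π partner than a styrene. It also needs an extra protecting group.
- Comparison: on stereocontrol it is stronger than the chosen route, whose arylation of a 3-arylchromone has no direct precedent. The chosen route offers the correct C4 oxidation state from the start and a key step with no stereochemical demand.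

Alternative 3: The flavanone C2–C3 bond is cut, leading to diazo ketone A9, which has two ortho 4-benzyloxybenzyl ethers. A chiral dirhodium tetracarboxylate would form a carbenoid at C3. Insertion into a benzylic C–H bond of one ether closes ring C and gives A8 after C3 equilibration.
- For: the hindered bond is made intramolecularly. C2 is set in the ring-forming step by a catalyst class with precedent in ether C–H insertion. The second, identical ether remains as a protecting group.
- Against: the carbenoid can attack the ether oxygen instead, giving a five-membered oxonium ylide and a 1,2-benzyl shift. It can also add to the electron-rich benzyl rings or to the silyl ether oxygen. A9 needs a diazo transfer onto a hindered ketone and three kinds of protecting group.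
- Comparison: it is stronger in that the stereo-determining step is intramolecular and of a known class. The chosen route avoids carbenoid chemoselectivity, uses one kind of protecting group and a metal-free ring construction.

Key step: step 12

Assumption: 4 and 9 are taken as purchasable, and the (S)-bisphosphine in step 13 is assumed to direct aryl transfer as it does with cyclohexenone, where the (S) ligand gives the (S) ketone, which maps onto 2S here; the antipodal ligand would be used if the sense were reversed.

## Route

Step 1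
Reactants: 1 2,4,6-trihydroxyacetophenone
Product: 2 1-[2,4-bis(benzyloxy)-6-hydroxyphenyl]ethanone
Conditions: BnBr (2.1 equiv), K2CO3, DMF, 20 to 60 °C
Reagents that add atoms: benzyl bromide, BrCc1ccccc1
Why: Williamson etherification; the remaining ortho hydroxyl is hydrogen-bonded to the acetyl carbonyl and is alkylated much more slowly, so the reaction should stop at the dibenzyl ether.

Step 2
Reactants: 2 1-[2,4-bis(benzyloxy)-6-hydroxyphenyl]ethanone
Product: 3 5,7-bis(benzyloxy)-4-oxo-4H-chromene-3-carbaldehyde
Conditions: POCl3 (3 equiv), DMF, 0 to 50 °C; then ice/H2O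
Reagents that add atoms: N,N-dimethylformamide, CN(C)C=O; water, O
Why: Vilsmeier–Haack double formylation of the acetyl methyl group, closure through the free phenol and hydrolysis of the iminium salt is the standard entry to 3-formylchromones; the acyl-deactivated arene should not be formylated.

Step 3
Reactants: 4 dimethyl (1-diazo-2-oxopropyl)phosphonate
Product: 5 dimethyl [1-(benzyloxy)-2-oxopropyl]phosphonate (racemic)
Conditions: BnOH (2 equiv), Rh2(OAc)4 (1 mol%), toluene, 80 °C, slow addition of 4
Reagents that add atoms: benzyl alcohol, OCc1ccccc1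
Why: Dirhodium-carbenoid O–H insertion; loss of N2 gives an electrophilic carbenoid that is trapped by the alcohol oxygen faster than it rearranges, which places the benzyloxy group on the phosphonate carbon.

Step 4
Reactants: 3 5,7-bis(benzyloxy)-4-oxo-4H-chromene-3-carbaldehyde; 5 dimethyl [1-(benzyloxy)-2-oxopropyl]phosphonate
Product: 6 (3Z)-3-(benzyloxy)-4-[5,7-bis(benzyloxy)-4-oxo-4H-chromen-3-yl]but-3-en-2-one
Conditions: NaH (1.05 equiv), THF, 0 °C; then 3, 0 to 20 °C
Reagents that add atoms: none
Why: Horner–Wadsworth–Emmons olefination with a stabilised ketophosphonate anion, which should attack the aldehyde and not chromone C2; reversible addition should favour the Z enone with the chromonyl group trans to acetyl, and any E isomer is removed by chromatography.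

Step 5
Reactants: 6 (3Z)-3-(benzyloxy)-4-[5,7-bis(benzyloxy)-4-oxo-4H-chromen-3-yl]but-3-en-2-one
Product: 7 (3Z)-3-(benzyloxy)-4-[5,7-bis(benzyloxy)-4-oxo-4H-chromen-3-yl]buta-1,3-dien-2-yl trifluoromethanesulfonate
Conditions: KN(SiMe3)2 (1.1 equiv), THF, −78 °C; then PhNTf2 (1.2 equiv), −78 to 0 °C
Reagents that add atoms: N-phenylbis(trifluoromethanesulfonimide), O=S(=O)(N(c1ccccc1)S(=O)(=O)C(F)(F)F)C(F)(F)F
Why: Kinetic deprotonation of the only enolisable position (the methyl ketone) by a hindered amide and O-sulfonylation of the cross-conjugated enolate is the standard enone to dienyl triflate conversion; the low temperature should keep the Z geometry.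

Step 6
Reactants: 7 (3Z)-3-(benzyloxy)-4-[5,7-bis(benzyloxy)-4-oxo-4H-chromen-3-yl]buta-1,3-dien-2-yl trifluoromethanesulfonate
Product: 8 5,7-bis(benzyloxy)-3-[(1Z)-2-(benzyloxy)buta-1,3-dien-1-yl]-4H-chromen-4-one
Conditions: Pd(OAc)2 (5 mol%), PPh3 (10 mol%), HCO2H (2 equiv), Bu3N (3 equiv), DMF, 60 °C
Reagents that add atoms: none
Why: Palladium-catalysed formate reduction of an enol triflate; oxidative addition of zerovalent palladium, formate exchange, loss of CO2 and reductive elimination replace OTf by H without a hydride nucleophile that could reduce the chromone, and the amine buffer protects the acid-labile enol ether.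

Step 7
Reactants: 9 1-(2,6-dihydroxy-4-methoxyphenyl)ethanone
Product: 10 1-[2-(benzyloxy)-6-hydroxy-4-methoxyphenyl]ethanone
Conditions: BnBr (1.05 equiv), K2CO3, acetone, reflux
Reagents that add atoms: benzyl bromide, BrCc1ccccc1
Why: Williamson monobenzylation; after the first alkylation the remaining hydroxyl is chelated to the acetyl group, so the reaction should stop at the monoether.

Step 8
Reactants: 10 1-[2-(benzyloxy)-6-hydroxy-4-methoxyphenyl]ethanone; 11 diethyl oxalate
Product: 13 ethyl 5-(benzyloxy)-7-methoxy-4-oxo-4H-chromene-2-carboxylate, via diketo ester 12 (not isolated)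
Conditions: NaOEt (4 equiv), EtOH, 0 to 78 °C; then conc. HCl to pH 1, EtOH, 70 °C
Reagents that add atoms: none
Why: Crossed Claisen condensation of the acetophenone enolate with the non-enolisable diester gives 12, and acid-catalysed cyclodehydration through the free ortho phenol closes the pyranone, the classical chromone-2-carboxylate synthesis.

Step 9
Reactants: 13 ethyl 5-(benzyloxy)-7-methoxy-4-oxo-4H-chromene-2-carboxylate
Product: 14 5-(benzyloxy)-2-(hydroxymethyl)-7-methoxy-4H-chromen-4-one
Conditions: NaBH4 (1.2 equiv), MeOH, 0 °C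
Reagents that add atoms: none
Why: Borohydride reduction of an activated ester; the carboxylate sits on an oxygen-bearing, enone-conjugated carbon and is reduced at 0 °C, whereas the vinylogous-ester carbonyl of the chromone is inert on this time scale, a selectivity established for chromone-2-carboxylates.

Step 10
Reactants: 14 5-(benzyloxy)-2-(hydroxymethyl)-7-methoxy-4H-chromen-4-one
Product: 15 5-(benzyloxy)-7-methoxy-4-oxo-4H-chromene-2-carbaldehyde
Conditions: Dess–Martin periodinane (1.3 equiv), NaHCO3, CH2Cl2, 20 °C
Reagents that add atoms: none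
Why: Dess–Martin oxidation of a primary alcohol under buffered, non-basic conditions stops at the aldehyde and leaves the benzyl ether and the pyranone untouched.

Step 11
Reactants: 15 5-(benzyloxy)-7-methoxy-4-oxo-4H-chromene-2-carbaldehyde; 4 dimethyl (1-diazo-2-oxopropyl)phosphonate
Product: 16 5-(benzyloxy)-2-ethynyl-7-methoxy-4H-chromen-4-one
Conditions: 4 (1.3 equiv), NaOMe (1.3 equiv), THF, −78 °C; then 15, −78 to 0 °C
Reagents that add atoms: none
Why: Seyferth–Gilbert homologation in the Ohira–Bestmann variant; methoxide removes the acetyl group of 4, the diazomethylphosphonate anion adds to the aldehyde, and loss of dimethyl phosphate and N2 with 1,2-hydrogen shift gives the terminal alkyne, while the use of stoichiometric methoxide in THF leaves no alkoxide to add to the electrophilic alkyne.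

Step 12
Reactants: 8 5,7-bis(benzyloxy)-3-[(1Z)-2-(benzyloxy)buta-1,3-dien-1-yl]-4H-chromen-4-one; 16 5-(benzyloxy)-2-ethynyl-7-methoxy-4H-chromen-4-one
Product: 18 5,7-bis(benzyloxy)-3-{2-(benzyloxy)-5-[5-(benzyloxy)-7-methoxy-4-oxo-4H-chromen-2-yl]phenyl}-4H-chromen-4-one, via cyclohexa-1,4-diene cycloadduct 17 (not isolated)
Conditions: toluene, BHT (5 mol%), 110 °C, sealed tube; then DDQ (1.2 equiv), 20 °C
Reagents that add atoms: none
Why: The s-cis 2-benzyloxydiene of 8 (HOMO raised by the enol ether) and the alkyne of 16 (LUMO lowered by conjugation through C2=C3 to the C4 carbonyl, a vinylogous ynone) should combine in a concerted, suprafacial thermal [4+2] cycloaddition, the closest known reaction type being the Diels–Alder reaction of 2-alkoxy- and 2-silyloxybutadienes with acetylenic ketones and esters followed by quinone dehydrogenation to aryl ethers. The six-membered carbocycle closes by intermolecular cycloaddition in which both new σ bonds (C2'–C3' and C1'–C6') form in one step, giving cyclohexa-1,4-diene 17. DDQ then abstracts hydride from the doubly allylic carbon that carries the chromonyl group and a proton is lost, so 17 should aromatise to the benzyl aryl ether 18 at room temperature. No stereocentre has to be controlled, because the single sp3 centre of 17 is planarised on aromatisation. The selectivity that matters is regiochemical: the diene terminus next to the benzyloxy-bearing carbon (the β-carbon of the enol ether, with the larger HOMO coefficient) must bond to the terminal alkyne carbon (the larger LUMO coefficient), which places oxygen para to the flavone-bearing carbon, and the unsubstituted alkyne terminus is also the one that fits best against the substituted diene terminus. The Z geometry of 8 keeps the chromonyl group outside the s-cis diene, which permits the cycloaddition and forbids a 6π electrocyclisation onto the chromone C2=C3 bond, and the alternative diene that includes that push–pull double bond is far less reactive.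

Step 13
Reactants: 18 5,7-bis(benzyloxy)-3-{2-(benzyloxy)-5-[5-(benzyloxy)-7-methoxy-4-oxo-4H-chromen-2-yl]phenyl}-4H-chromen-4-one; 19 [4-(benzyloxy)phenyl]boronic acid
Product: 21 (2S,3R)-5,7-bis(benzyloxy)-3-{2-(benzyloxy)-5-[5-(benzyloxy)-7-methoxy-4-oxo-4H-chromen-2-yl]phenyl}-2-[4-(benzyloxy)phenyl]-2,3-dihydro-4H-chromen-4-one, via cis-2,3 epimer 20 (not isolated)
Conditions: 19 (3 equiv), [RhCl(C2H4)2]2 (5 mol%), (S)-MeO-F12-BIPHEP (11 mol%), KOH (20 mol%), toluene/H2O (10:1), 40 °C; then Et3N (0.2 equiv), CH2Cl2, 20 °C
Reagents that add atoms: none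
Why: Proposed new method: the aryl–rhodium species formed by transmetalation from 19 is expected to insert the C2=C3 bond of the isoflavone half of 18 (the flavone half is blocked by its C2 aryl group), delivering the aryl group to C2 on the face set by the (S)-bisphosphine and giving an oxa-π-allyl rhodium enolate that water protonates; the closest known reaction type is the rhodium-catalysed asymmetric 1,4-addition of arylboronic acids to 3-unsubstituted chromones (Hayashi–Miyaura reaction), which has not been shown with a 3-aryl substituent; kinetic protonation may give cis 20, and the doubly activated C3–H lets triethylamine convert it into the diequatorial trans isomer 21 without touching C2.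

Step 14
Reactants: 21 (2S,3R)-5,7-bis(benzyloxy)-3-{2-(benzyloxy)-5-[5-(benzyloxy)-7-methoxy-4-oxo-4H-chromen-2-yl]phenyl}-2-[4-(benzyloxy)phenyl]-2,3-dihydro-4H-chromen-4-one
Product: 22 (2S,3R)-5,7-dihydroxy-3-[2-hydroxy-5-(5-hydroxy-7-methoxy-4-oxo-4H-chromen-2-yl)phenyl]-2-(4-hydroxyphenyl)-2,3-dihydro-4H-chromen-4-one
Conditions: H2 (1 atm), 10% Pd/C, THF/MeOH (1:1), 20 °C
Reagents that add atoms: none
Why: Heterogeneous hydrogenolysis of the five benzyl aryl ethers; the methyl ether is inert, the flavone double bond and the aryl ketone are reduced much more slowly at 1 atm, and the neutral medium avoids ring opening at C2, so the (2S,3R) configuration should be carried into 22.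

## Compound list

1 | 2,4,6-trihydroxyacetophenone | CC(=O)c1c(O)cc(O)cc1O | starting material
2 | 1-[2,4-bis(benzyloxy)-6-hydroxyphenyl]ethanone | CC(=O)c1c(O)cc(OCc2ccccc2)cc1OCc1ccccc1 | intermediate
3 | 5,7-bis(benzyloxy)-4-oxo-4H-chromene-3-carbaldehyde | O=Cc1coc2cc(OCc3ccccc3)cc(OCc3ccccc3)c2c1=O | intermediate
4 | dimethyl (1-diazo-2-oxopropyl)phosphonate | COP(=O)(OC)C(=[N+]=[N-])C(C)=O | starting material
5 | dimethyl [1-(benzyloxy)-2-oxopropyl]phosphonate (racemic) | COP(=O)(OC)C(OCc1ccccc1)C(C)=O | intermediate
6 | (3Z)-3-(benzyloxy)-4-[5,7-bis(benzyloxy)-4-oxo-4H-chromen-3-yl]but-3-en-2-one | CC(=O)/C(OCc1ccccc1)=C/c1coc2cc(OCc3ccccc3)cc(OCc3ccccc3)c2c1=O | intermediate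
7 | (3Z)-3-(benzyloxy)-4-[5,7-bis(benzyloxy)-4-oxo-4H-chromen-3-yl]buta-1,3-dien-2-yl trifluoromethanesulfonate | C=C(OS(=O)(=O)C(F)(F)F)/C(OCc1ccccc1)=C/c1coc2cc(OCc3ccccc3)cc(OCc3ccccc3)c2c1=O | intermediate
8 | 5,7-bis(benzyloxy)-3-[(1Z)-2-(benzyloxy)buta-1,3-dien-1-yl]-4H-chromen-4-one | C=C/C(OCc1ccccc1)=C/c1coc2cc(OCc3ccccc3)cc(OCc3ccccc3)c2c1=O | intermediate
9 | 1-(2,6-dihydroxy-4-methoxyphenyl)ethanone | CC(=O)c1c(O)cc(OC)cc1O | starting material
10 | 1-[2-(benzyloxy)-6-hydroxy-4-methoxyphenyl]ethanone | CC(=O)c1c(O)cc(OC)cc1OCc1ccccc1 | intermediate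
11 | diethyl oxalate | CCOC(=O)C(=O)OCC | starting material
12 | ethyl 4-[2-(benzyloxy)-6-hydroxy-4-methoxyphenyl]-2,4-dioxobutanoate | CCOC(=O)C(=O)CC(=O)c1c(O)cc(OC)cc1OCc1ccccc1 | intermediate
13 | ethyl 5-(benzyloxy)-7-methoxy-4-oxo-4H-chromene-2-carboxylate | CCOC(=O)c1cc(=O)c2c(OCc3ccccc3)cc(OC)cc2o1 | intermediate
14 | 5-(benzyloxy)-2-(hydroxymethyl)-7-methoxy-4H-chromen-4-one | COc1cc(OCc2ccccc2)c2c(=O)cc(CO)oc2c1 | intermediate
15 | 5-(benzyloxy)-7-methoxy-4-oxo-4H-chromene-2-carbaldehyde | COc1cc(OCc2ccccc2)c2c(=O)cc(C=O)oc2c1 | intermediate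
16 | 5-(benzyloxy)-2-ethynyl-7-methoxy-4H-chromen-4-one | C#Cc1cc(=O)c2c(OCc3ccccc3)cc(OC)cc2o1 | intermediate
17 | 5,7-bis(benzyloxy)-3-{6-(benzyloxy)-3-[5-(benzyloxy)-7-methoxy-4-oxo-4H-chromen-2-yl]cyclohexa-2,5-dien-1-yl}-4H-chromen-4-one (racemic) | COc1cc(OCc2ccccc2)c2c(=O)cc(C3=CC(c4coc5cc(OCc6ccccc6)cc(OCc6ccccc6)c5c4=O)C(OCc4ccccc4)=CC3)oc2c1 | intermediate
18 | 5,7-bis(benzyloxy)-3-{2-(benzyloxy)-5-[5-(benzyloxy)-7-methoxy-4-oxo-4H-chromen-2-yl]phenyl}-4H-chromen-4-one | COc1cc(OCc2ccccc2)c2c(=O)cc(-c3ccc(OCc4ccccc4)c(-c4coc5cc(OCc6ccccc6)cc(OCc6ccccc6)c5c4=O)c3)oc2c1 | intermediate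
19 | [4-(benzyloxy)phenyl]boronic acid | OB(O)c1ccc(OCc2ccccc2)cc1 | starting material
20 | (2S,3S)-5,7-bis(benzyloxy)-3-{2-(benzyloxy)-5-[5-(benzyloxy)-7-methoxy-4-oxo-4H-chromen-2-yl]phenyl}-2-[4-(benzyloxy)phenyl]-2,3-dihydro-4H-chromen-4-one (2,3-cis) | COc1cc(OCc2ccccc2)c2c(=O)cc(-c3ccc(OCc4ccccc4)c([C@@H]4C(=O)c5c(OCc6ccccc6)cc(OCc6ccccc6)cc5O[C@@H]4c4ccc(OCc5ccccc5)cc4)c3)oc2c1 | intermediate
21 | (2S,3R)-5,7-bis(benzyloxy)-3-{2-(benzyloxy)-5-[5-(benzyloxy)-7-methoxy-4-oxo-4H-chromen-2-yl]phenyl}-2-[4-(benzyloxy)phenyl]-2,3-dihydro-4H-chromen-4-one (2,3-trans) | COc1cc(OCc2ccccc2)c2c(=O)cc(-c3ccc(OCc4ccccc4)c([C@H]4C(=O)c5c(OCc6ccccc6)cc(OCc6ccccc6)cc5O[C@@H]4c4ccc(OCc5ccccc5)cc4)c3)oc2c1 | intermediate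
22 | (2S,3R)-5,7-dihydroxy-3-[2-hydroxy-5-(5-hydroxy-7-methoxy-4-oxo-4H-chromen-2-yl)phenyl]-2-(4-hydroxyphenyl)-2,3-dihydro-4H-chromen-4-one | COc1cc(O)c2c(=O)cc(-c3ccc(O)c([C@H]4C(=O)c5c(O)cc(O)cc5O[C@@H]4c4ccc(O)cc4)c3)oc2c1 | target

## Step count and risk

Total: 14 steps. The longest linear sequence is 8 steps (steps 1, 2, 4, 5, 6, 12, 13, 14). The alkyne arm (steps 7 to 11, then 12 to 14) is equally long.

Step 13 (proposed new method).
- Risk: the aryl–rhodium species may insert too slowly into a trisubstituted double bond that carries a twisted ortho-substituted aryl group, so that protodeboronation of 19 wins. Facial selectivity may be poor because the 3-aryl group changes how the substrate sits in the chiral pocket. Base may open the product ring and erode C2.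
- Fallback, with known chemistry, from 18 back to 21: [4-(benzyloxy)phenyl]magnesium bromide F1 (from 1-(benzyloxy)-4-bromobenzene and magnesium) would be added with CuBr·SMe2 and chlorotrimethylsilane in THF at −78 °C, the silyl-accelerated cuprate addition established for chromones. This would give the racemic silyl enol ether F2. Mild acid hydrolysis and amine equilibration would give the racemic trans ketone, which is 21 together with its (2R,3S) enantiomer F3. Preparative chromatography on a chiral stationary phase would remove F3 and return 21.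

Step 12 (key step).
- Risk: the vinylogous ynone may be too weak a dienophile, so that cycloaddition is slow and the enol ether diene degrades thermally or by adventitious acid. Regioselectivity may be eroded because the chromonyl group at the diene terminus also polarises the diene.
- Fallback, from 8 (using 10) back to 18: 8 would be heated with tert-butyl propiolate, a far stronger dienophile of the same polarity, to give the cyclohexadiene ester F4. DDQ would aromatise it to tert-butyl 4-(benzyloxy)-3-[5,7-bis(benzyloxy)-4-oxo-4H-chromen-3-yl]benzoate F5. Trifluoroacetic acid in CH2Cl2 would release the benzoic acid F6, which would be esterified with the phenol of 10 (carbodiimide, DMAP) to give aryl ester F7. Baker–Venkataraman rearrangement with LiN(SiMe3)2 would give the 1,3-diketone F8, and acid-catalysed cyclodehydration (p-TsOH, toluene) would close the flavone pyranone to give 18.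

Step 5.
- Risk: the potassium dienolate may add to C2 of a chromone instead of being sulfonylated, or the enol ether geometry may scramble. The fallback also bypasses steps 4 and 6.
- Fallback, from 3 back to 8: methyl diazo(dimethoxyphosphoryl)acetate F9 (from trimethyl phosphonoacetate by diazo transfer) would undergo the same Rh2(OAc)4-catalysed insertion into benzyl alcohol, giving methyl 2-(benzyloxy)-2-(dimethoxyphosphoryl)acetate F10. Horner–Wadsworth–Emmons reaction with 3 (NaH, THF) would give the Z acrylate F11. i-Bu2AlH in CH2Cl2 at −78 °C would give the allylic alcohol F12, and MnO2 the enal F13. Wittig methylenation with Ph3P=CH2 would give 8. This sequence exposes the chromone to a hydride reagent, which is why it is the reserve.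

Step 11.
- Risk: alkoxide may add to the activated alkyne as it forms, or the very electrophilic aldehyde may be tied up as a hemiacetal, so that homologation stalls.
- Fallback, from 15 back to 16: CBr4 and PPh3 in CH2Cl2 would give the dibromoalkene F14. Bu3SnH with Pd(PPh3)4 would remove the bromine trans to the ring and give the Z bromoalkene F15. Anti-elimination with Bu4NF·3H2O in DMF would give 16.

Step 14.
- Risk: over-reduction, that is hydrogenolysis of the benzylic C2–O1 bond or saturation of the flavone double bond, before the last hindered benzyl ethers have left.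
- Fallback, from 21 directly to 22: Lewis-acid debenzylation with BCl3 and pentamethylbenzene as cation scavenger in CH2Cl2 at −78 °C, which leaves the 7-methyl ether; no new compound is involved.

## Further compounds

F1 | step 13 | [4-(benzyloxy)phenyl]magnesium bromide | Br[Mg]c1ccc(OCc2ccccc2)cc1
F2 | step 13 | {[5,7-bis(benzyloxy)-3-{2-(benzyloxy)-5-[5-(benzyloxy)-7-methoxy-4-oxo-4H-chromen-2-yl]phenyl}-2-[4-(benzyloxy)phenyl]-2H-chromen-4-yl]oxy}trimethylsilane (racemic) | COc1cc(OCc2ccccc2)c2c(=O)cc(-c3ccc(OCc4ccccc4)c(C4=C(O[Si](C)(C)C)c5c(OCc6ccccc6)cc(OCc6ccccc6)cc5OC4c4ccc(OCc5ccccc5)cc4)c3)oc2c1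
F3 | step 13 | (2R,3S)-5,7-bis(benzyloxy)-3-{2-(benzyloxy)-5-[5-(benzyloxy)-7-methoxy-4-oxo-4H-chromen-2-yl]phenyl}-2-[4-(benzyloxy)phenyl]-2,3-dihydro-4H-chromen-4-one | COc1cc(OCc2ccccc2)c2c(=O)cc(-c3ccc(OCc4ccccc4)c([C@@H]4C(=O)c5c(OCc6ccccc6)cc(OCc6ccccc6)cc5O[C@H]4c4ccc(OCc5ccccc5)cc4)c3)oc2c1
F4 | step 12 | tert-butyl 4-(benzyloxy)-3-[5,7-bis(benzyloxy)-4-oxo-4H-chromen-3-yl]cyclohexa-1,4-diene-1-carboxylate (racemic) | CC(C)(C)OC(=O)C1=CC(c2coc3cc(OCc4ccccc4)cc(OCc4ccccc4)c3c2=O)C(OCc2ccccc2)=CC1
F5 | step 12 | tert-butyl 4-(benzyloxy)-3-[5,7-bis(benzyloxy)-4-oxo-4H-chromen-3-yl]benzoate | CC(C)(C)OC(=O)c1ccc(OCc2ccccc2)c(-c2coc3cc(OCc4ccccc4)cc(OCc4ccccc4)c3c2=O)c1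
F6 | step 12 | 4-(benzyloxy)-3-[5,7-bis(benzyloxy)-4-oxo-4H-chromen-3-yl]benzoic acid | OC(=O)c1ccc(OCc2ccccc2)c(-c2coc3cc(OCc4ccccc4)cc(OCc4ccccc4)c3c2=O)c1
F7 | step 12 | 2-acetyl-3-(benzyloxy)-5-methoxyphenyl 4-(benzyloxy)-3-[5,7-bis(benzyloxy)-4-oxo-4H-chromen-3-yl]benzoate | CC(=O)c1c(OC(=O)c2ccc(OCc3ccccc3)c(-c3coc4cc(OCc5ccccc5)cc(OCc5ccccc5)c4c3=O)c2)cc(OC)cc1OCc1ccccc1
F8 | step 12 | 1-[2-(benzyloxy)-6-hydroxy-4-methoxyphenyl]-3-{4-(benzyloxy)-3-[5,7-bis(benzyloxy)-4-oxo-4H-chromen-3-yl]phenyl}propane-1,3-dione | COc1cc(O)c(C(=O)CC(=O)c2ccc(OCc3ccccc3)c(-c3coc4cc(OCc5ccccc5)cc(OCc5ccccc5)c4c3=O)c2)c(OCc2ccccc2)c1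
F9 | step 5 | methyl diazo(dimethoxyphosphoryl)acetate | COC(=O)C(=[N+]=[N-])P(=O)(OC)OC
F10 | step 5 | methyl 2-(benzyloxy)-2-(dimethoxyphosphoryl)acetate (racemic) | COC(=O)C(OCc1ccccc1)P(=O)(OC)OC
F11 | step 5 | methyl (2Z)-2-(benzyloxy)-3-[5,7-bis(benzyloxy)-4-oxo-4H-chromen-3-yl]prop-2-enoate | COC(=O)/C(OCc1ccccc1)=C/c1coc2cc(OCc3ccccc3)cc(OCc3ccccc3)c2c1=O
F12 | step 5 | 5,7-bis(benzyloxy)-3-[(1Z)-2-(benzyloxy)-3-hydroxyprop-1-en-1-yl]-4H-chromen-4-one | OC/C(OCc1ccccc1)=C/c1coc2cc(OCc3ccccc3)cc(OCc3ccccc3)c2c1=O
F13 | step 5 | (2Z)-2-(benzyloxy)-3-[5,7-bis(benzyloxy)-4-oxo-4H-chromen-3-yl]prop-2-enal | O=C/C(OCc1ccccc1)=C/c1coc2cc(OCc3ccccc3)cc(OCc3ccccc3)c2c1=O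
F14 | step 11 | 5-(benzyloxy)-2-(2,2-dibromoethenyl)-7-methoxy-4H-chromen-4-one | COc1cc(OCc2ccccc2)c2c(=O)cc(C=C(Br)Br)oc2c1
F15 | step 11 | 5-(benzyloxy)-2-[(Z)-2-bromoethenyl]-7-methoxy-4H-chromen-4-one | COc1cc(OCc2ccccc2)c2c(=O)cc(/C=C\Br)oc2c1
F0 | step 14 | none | none
A1 | alternative 1 | (2S,3R)-5,7-bis(benzyloxy)-3-[2-(benzyloxy)-5-(5-hydroxy-7-methoxy-4-oxo-4H-chromen-2-yl)phenyl]-2-[4-(benzyloxy)phenyl]-2,3-dihydro-4H-chromen-4-one | COc1cc(O)c2c(=O)cc(-c3ccc(OCc4ccccc4)c([C@H]4C(=O)c5c(OCc6ccccc6)cc(OCc6ccccc6)cc5O[C@@H]4c4ccc(OCc5ccccc5)cc4)c3)oc2c1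
A2 | alternative 1 | 2-iodo-5-methoxybenzene-1,3-diol | COc1cc(O)c(I)c(O)c1
A3 | alternative 1 | (2S,3R)-5,7-bis(benzyloxy)-3-[2-(benzyloxy)-5-ethynylphenyl]-2-[4-(benzyloxy)phenyl]-2,3-dihydro-4H-chromen-4-one | C#Cc1ccc(OCc2ccccc2)c([C@H]2C(=O)c3c(OCc4ccccc4)cc(OCc4ccccc4)cc3O[C@@H]2c2ccc(OCc3ccccc3)cc2)c1
A4 | alternative 1 | carbon monoxide | [C-]#[O+]
A5 | alternative 2 | benzyl {2-[(2S,3S,4R)-5,7-bis(benzyloxy)-2-[4-(benzyloxy)phenyl]-4-methoxy-3,4-dihydro-2H-chromen-3-yl]-4-[5-(benzyloxy)-7-methoxy-4-oxo-4H-chromen-2-yl]phenyl} carbonate (2,3-trans-4-methoxyflavan) | COc1cc(OCc2ccccc2)c2c(=O)cc(-c3ccc(OC(=O)OCc4ccccc4)c([C@H]4[C@@H](OC)c5c(OCc6ccccc6)cc(OCc6ccccc6)cc5O[C@@H]4c4ccc(OCc5ccccc5)cc4)c3)oc2c1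
A6 | alternative 2 | 3,5-bis(benzyloxy)-2-(dimethoxymethyl)phenol | COC(OC)c1c(O)cc(OCc2ccccc2)cc1OCc1ccccc1
A7 | alternative 2 | benzyl {4-[5-(benzyloxy)-7-methoxy-4-oxo-4H-chromen-2-yl]-2-[(E)-2-(4-(benzyloxy)phenyl)ethenyl]phenyl} carbonate | COc1cc(OCc2ccccc2)c2c(=O)cc(-c3ccc(OC(=O)OCc4ccccc4)c(/C=C/c4ccc(OCc5ccccc5)cc4)c3)oc2c1
A8 | alternative 3 | (2S,3R)-7-(benzyloxy)-5-{[4-(benzyloxy)benzyl]oxy}-3-{5-[5-(benzyloxy)-7-methoxy-4-oxo-4H-chromen-2-yl]-2-[(tert-butyldimethylsilyl)oxy]phenyl}-2-[4-(benzyloxy)phenyl]-2,3-dihydro-4H-chromen-4-one | COc1cc(OCc2ccccc2)c2c(=O)cc(-c3ccc(O[Si](C)(C)C(C)(C)C)c([C@H]4C(=O)c5c(OCc6ccc(OCc7ccccc7)cc6)cc(OCc6ccccc6)cc5O[C@@H]4c4ccc(OCc5ccccc5)cc4)c3)oc2c1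
A9 | alternative 3 | 1-(4-(benzyloxy)-2,6-bis{[4-(benzyloxy)benzyl]oxy}phenyl)-2-{5-[5-(benzyloxy)-7-methoxy-4-oxo-4H-chromen-2-yl]-2-[(tert-butyldimethylsilyl)oxy]phenyl}-2-diazoethan-1-one | COc1cc(OCc2ccccc2)c2c(=O)cc(-c3ccc(O[Si](C)(C)C(C)(C)C)c(C(=[N+]=[N-])C(=O)c4c(OCc5ccc(OCc6ccccc6)cc5)cc(OCc5ccccc5)cc4OCc4ccc(OCc5ccccc5)cc4)c3)oc2c1
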